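The ratio of c(second substrate) in cedar to that in birch is 2.20, yet the mean of the last 3 target readings in cedar over the same mean in birch is 0.948. With a scatter of 1 percentage point per reading, I can read no effect there.

| setting | birch | elm | cedar | midnight | autumn | summer |
|---|---|---|---|---|---|---|
| starting material | 0.050 M | 0.050 M | 0.050 M | 0.050 M | 0.050 M | 0.050 M |
| second substrate | 0.050 M | 0.070 M | 0.11 M | 0.0500 M | 0.0500 M | 0.0500 M (fed, over 15 min) |
| partner | 0.025 M | 0.025 M | 0.025 M | 0.0250 M (fed, over 15 min) | 0.0250 M | 0.0250 M |
| free catalyst | 30 µM | 30 µM | 30 µM | 30 µM | 30 µM | 30 µM |
| remark | run made earlier | run made earlier | run made earlier | all else is in the flask from the start; the feed brings no volume worth counting | everything together at the start | all else is in the flask from the start; the feed brings no volume worth counting |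
| time |  |  |  | 80 min | 80 min | 80 min |

- birch (time / min: target / %): 4.00: 5.2; 6.00: 7.3; 10.0: 10.8; 20.0: 16.1; 30.0: 15.1; 50.0: 16.5
- elm (time / min: target / %): 4.00: 7.0; 6.00: 6.9; 10.0: 8.9; 20.0: 15.7; 30.0: 16.0; 50.0: 14.6
- cedar (time / min: target / %): 4.00: 4.8; 6.00: 7.3; 10.0: 11.9; 20.0: 13.6; 30.0: 16.7; 50.0: 14.9

(scatter of a reading: 1 percentage point)

- the numbers in the tables scatter by 1 percentage point (one standard deviation)

- the flask with the highest amount of target, in percent of the starting material charged ("all alike" if they lie within 1.5 percentage points) (midnight / autumn / summer / all alike)
- final target, as a percentage of the starting material charged, in midnight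
- final target, as a percentage of the starting material charged, in autumn
- final target, as a percentage of the starting material charged, in summer

So I freeze the level: the 9 readings from 20.0 min onward average 15.5%.

I then treat the rise as exponential. The three runs average 10.5% at 10.0 min, which gives 8.75 min. This is my settling time, the time constant: the time in which the gap to the level shrinks by a factor of e. The second way uses the readings at 4.00 min, which average 5.67% and give 8.77 min. The two ways share the level but use different readings, and they agree, so I trust the number.

In midnight and summer the feed ends at 15 min. The 65.0 min that follow are longer than the settling time, 7.43 times over. A late start should therefore be forgotten by the end, and I put the three flasks at 15.5%. For summer the cedar ratio supports this, though it was read at a c(second substrate) above that of birch, 0.050 M, and the feed in summer begins from nothing. For midnight it stays an assumption, because c(partner) was 0.025 M in birch and equal in cedar.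

The forecast says all alike, with 14% for midnight, 15.5% for autumn and 15% for summer, so it stands lower than my level for midnight. Its ground: “The sharp plateau argues against a second-order partner loss, so slow addition shouldn't bring much gain.”

The flasks come out all alike: midnight 13.0%, autumn 13.4%, summer 13.4%.

    starting material + free catalyst ⇌ catalyst intermediate A (K = 2000 M⁻¹, k = 37000 M⁻¹ min⁻¹)
    partner + catalyst intermediate A → free catalyst + target (k = 1100 M⁻¹ min⁻¹)
    second substrate + free catalyst ⇌ catalyst intermediate B (K = 14.0 M⁻¹, k = 1300 M⁻¹ min⁻¹)
    partner + catalyst intermediate B → free catalyst + second product (k = 340 M⁻¹ min⁻¹)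
    2 catalyst intermediate A ⇌ resting dimer (K = 1.40 × 10⁶ M⁻¹, k = 490 M⁻¹ min⁻¹)
    starting material + target → side product (k = 0.740 M⁻¹ min⁻¹)

Autumn also holds 47.0% side product at 80.0 min, in percent of the starting material charged. Midnight has 6.94% target at 15.0 min and 13.0% at 80.0 min, after the 7.43 settling times. It ends 0.40 points below autumn, less than the margin of 1.5 points.

Autumn read at 5.0 h is 34.3 settling times in, so my reckoning keeps it at 15.5%. The computed target there is 5.99%, with 80.9% side product, so the frozen level fails at that time.

The readings stem from a simulated flask from invented constants; the scatter is artificial.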